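**Plan**

- Retrosynthesis: the δ-lactone is cut first at C12–C13 and C10–O11 (formaldehyde aldol, lactonization), then the C18–C19 bond of the ether bridge (radical closure), then O17–C18 and C16–O17 (O–H insertion on a C16 alcohol made from a ring A dienone), then C4–C2 (Ireland–Claisen), and last ring C at C7–C8 and C4–C9 (Diels–Alder of a ring A dienyl).
- Forward: ring A is carried as a bromo ketal and made into a 1-substituted butadiene; the cycloaddition builds ring C on C13; iodolactone, inversion and a [3,3] shift put the propanoate on C4; ring A is unmasked, oxidized to the dienone, hydroxylated at C16 and etherified; the tetrahydrofuran bridge closes; the lactone ring is made last.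
- Enabling feature: O17–C18 spans C16 and C19 across the gem-dimethyl carbon C20 of ring A (C13, C14, C15, C16, C20, C19), so a CH2 radical on the C16 oxygen sits over C19 of the C13=C19 enone (C14 ketone) and closes 5-exo.
- Stereochemistry: C7 and C8 from a catalytic enantioselective endo Diels–Alder; C4 and C2 relayed from C8 (iodolactone, Mitsunobu inversion, boat Ireland–Claisen); C16 from a ligand-controlled conjugate borylation; C19 from C16 through the tether; C13 from attack anti to the C20 methyl.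

Key step: step 18

Numbering and shorthand: atom numbers are those of the target (C1–C3 propanoic acid chain; ring C = C4–C9 with C10 on C8; C12 lactone CH2; ring A as above; O17 and C18 the ether bridge). "A-ketal" = 8,8-dimethyl-1,4-dioxaspiro[4.5]dec-6-en-6-yl, which is ring A with C14 as ethylene ketal, bonded through C13. tBu-box = 2,2′-(propane-2,2-diyl)bis(4-tert-butyl-4,5-dihydro-1,3-oxazole).

Assumption: the sense of induction of the two ligand-controlled steps (step 4, attack on the Cα re face of the chelated acrylimide with the (S,S) ligand; step 15, 16R with the named bisphosphine) is taken from the simple parent substrates; if either is reversed here, the enantiomeric ligand is used.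

Step 1
Reactants: 1 4,4-dimethylcyclohex-2-en-1-one
Product: 3 2-bromo-4,4-dimethylcyclohex-2-en-1-one, via trans-2,3-dibromo-4,4-dimethylcyclohexan-1-one 2 (not isolated)
Conditions: Br2, CH2Cl2, 0 °C; then Et3N, 0 °C → rt
Reagents that add atoms: bromine, BrBr
Why: Bromination–dehydrobromination, in which bromine adds across the enone alkene and triethylamine removes HBr from the α-bromo ketone, is the standard route to 2-bromo enones and tolerates the neopentyl β-carbon.

Step 2
Reactants: 3 2-bromo-4,4-dimethylcyclohex-2-en-1-one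
Product: 4 6-bromo-8,8-dimethyl-1,4-dioxaspiro[4.5]dec-6-ene
Conditions: HOCH2CH2OH, p-TsOH (cat.), benzene, reflux, azeotropic removal of water
Reagents that add atoms: ethane-1,2-diol, OCCO
Why: Acid-catalysed ketalization masks the ketone for the later enolate steps, and the alkene cannot migrate because the γ-carbon is quaternary.

Step 3
Reactants: 4 6-bromo-8,8-dimethyl-1,4-dioxaspiro[4.5]dec-6-ene; 5 2-[(1E)-buta-1,3-dien-1-yl]-4,4,5,5-tetramethyl-1,3,2-dioxaborolane
Product: 6 6-[(1E)-buta-1,3-dien-1-yl]-8,8-dimethyl-1,4-dioxaspiro[4.5]dec-6-ene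
Conditions: Pd(dppf)Cl2 (5 mol%), K3PO4, THF/H2O, 60 °C
Reagents that add atoms: none
Why: Suzuki–Miyaura coupling of an alkenyl bromide with an (E)-alkenylboronate retains both alkene geometries and gives the (E)-1-substituted butadiene needed for an ortho, endo cycloaddition.

Step 4
Reactants: 6 6-[(1E)-buta-1,3-dien-1-yl]-8,8-dimethyl-1,4-dioxaspiro[4.5]dec-6-ene; 7 3-(prop-2-enoyl)-1,3-oxazolidin-2-one
Product: 8 3-{[(1S,2R)-2-(A-ketal)cyclohex-3-en-1-yl]carbonyl}-1,3-oxazolidin-2-one
Conditions: [Cu((S,S)-tBu-box)](SbF6)2 (10 mol%), CH2Cl2, −20 °C → rt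
Reagents that add atoms: none
Why: Enantioselective Diels–Alder reaction catalysed by the cationic divalent copper bis(oxazoline) complex, which chelates the acrylimide: the unhindered terminal diene unit reacts with ortho regiochemistry and endo geometry, so ring A on C7 is cis to the acyl group on C8, and the (S,S) ligand leaves the Cα re face open, which fixes C7 and C8 in the absolute sense of the target.

Step 5
Reactants: 8 3-{[(1S,2R)-2-(A-ketal)cyclohex-3-en-1-yl]carbonyl}-1,3-oxazolidin-2-one
Product: 9 (1S,2R)-2-(A-ketal)cyclohex-3-ene-1-carboxylic acid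
Conditions: LiOH, H2O2, THF/H2O, 0 °C; Na2SO3; then 1 M HCl to pH 4
Reagents that add atoms: hydrogen peroxide, OO (as lithium hydroperoxide; oxygen of the acid OH)
Why: Hydroperoxide cleavage of the N-acyl oxazolidinone attacks the exocyclic carbonyl selectively and, after sulfite reduction of the peracid, frees the acid without epimerizing C8.

Step 6
Reactants: 9 (1S,2R)-2-(A-ketal)cyclohex-3-ene-1-carboxylic acid
Product: 10 4-iodo-8-(A-ketal)-6-oxabicyclo[3.2.1]octan-7-one (lactone oxygen on C6 cis to C10; iodine on C5 trans to it)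
Conditions: I2, KI, NaHCO3, THF/H2O, 0 °C → rt, dark
Reagents that add atoms: iodine, II
Why: Iodolactonization, in which the axial carboxylate opens the iodonium ion of the C5=C6 alkene at C6 from its own face (5-exo, anti addition), sets the C6 oxygen cis to C10 and the C5 iodine trans to it, while the hindered ring A alkene has no internal nucleophile and is left.

Step 7
Reactants: 10 4-iodo-8-(A-ketal)-6-oxabicyclo[3.2.1]octan-7-one
Product: 11 8-(A-ketal)-6-oxabicyclo[3.2.1]oct-3-en-7-one
Conditions: DBU, toluene, 80 °C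
Reagents that add atoms: none
Why: E2 dehydroiodination can use only H4, which is antiperiplanar to the axial C5–I bond (H6 is syn), so the C4=C5 alkene and thus the allylic lactone is formed.

Step 8
Reactants: 11 8-(A-ketal)-6-oxabicyclo[3.2.1]oct-3-en-7-one
Product: 12 methyl all-cis-5-hydroxy-6-(A-ketal)cyclohex-3-ene-1-carboxylate
Conditions: NaOMe (0.2 equiv), MeOH, 0 °C
Reagents that add atoms: methanol, CO
Why: Methoxide-catalysed transesterification opens the strained bridged lactone to the methyl ester and the C6 allylic alcohol without breaking a bond to a stereocentre, and the cold, catalytic base avoids epimerization at C8.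

Step 9
Reactants: 12 methyl all-cis-5-hydroxy-6-(A-ketal)cyclohex-3-ene-1-carboxylate
Product: 13 methyl 5-(propanoyloxy)-6-(A-ketal)cyclohex-3-ene-1-carboxylate (propanoate on C6 trans to ring A and to CO2Me)
Conditions: EtCO2H, PPh3, DIAD, THF, 0 °C → rt
Reagents that add atoms: propanoic acid, CCC(=O)O
Why: Mitsunobu esterification displaces the oxyphosphonium group by SN2, so the propanoate enters at C6 with inversion and now lies on the face opposite to C10, from which carbon is to be delivered to C4.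

Step 10
Reactants: 13 methyl 5-(propanoyloxy)-6-(A-ketal)cyclohex-3-ene-1-carboxylate
Product: 16 (2R)-2-[(1S,4R,5S)-5-(methoxycarbonyl)-4-(A-ketal)cyclohex-2-en-1-yl]propanoic acid, via silyl ketene acetal 14 (not isolated), via trimethylsilyl ester 15 (not isolated)
Conditions: LDA, THF/DMPU, −78 °C; TMSCl, −78 → 50 °C; then H2O, pH 5
Reagents that add atoms: chlorotrimethylsilane, C[Si](C)(C)Cl (silicon of 14 and 15 only; no atom of it remains in 16)
Why: Ireland–Claisen rearrangement: kinetic deprotonation of the unhindered propanoate CH2 (not the tertiary C8–H) in THF/DMPU gives the (Z)-silyl ketene acetal (methyl cis to OSiMe3), which rearranges suprafacially through the boat-like transition state usual for cyclohex-2-enyl esters, so the C4–C2 bond forms on the face of the C6 oxygen (trans to C10) and C2 is set as 2R.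

Step 11
Reactants: 16 (2R)-2-[(1S,4R,5S)-5-(methoxycarbonyl)-4-(A-ketal)cyclohex-2-en-1-yl]propanoic acid
Product: 17 benzyl (2R)-2-[(1S,4R,5S)-5-(methoxycarbonyl)-4-(A-ketal)cyclohex-2-en-1-yl]propanoate
Conditions: BnBr, K2CO3, DMF, rt
Reagents that add atoms: benzyl bromide, BrCc1ccccc1
Why: SN2 alkylation of the carboxylate gives a benzyl ester that survives all later acidic, basic and radical steps and is removed last under neutral conditions.

Step 12
Reactants: 17 benzyl (2R)-2-[(1S,4R,5S)-5-(methoxycarbonyl)-4-(A-ketal)cyclohex-2-en-1-yl]propanoate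
Product: 18 benzyl (2R)-2-[(1R,3S,4R)-3-(methoxycarbonyl)-4-(A-ketal)cyclohexyl]propanoate
Conditions: H2 (3 atm), RhCl(PPh3)3 (5 mol%), benzene/EtOH, rt
Reagents that add atoms: none
Why: Homogeneous hydrogenation with RhCl(PPh3)3 reduces the cis-disubstituted C5=C6 alkene selectively, because the trisubstituted C13=C19 alkene is shielded by the ketal carbon and quaternary C20 and the benzyl ester is inert to this catalyst.

Step 13
Reactants: 18 benzyl (2R)-2-[(1R,3S,4R)-3-(methoxycarbonyl)-4-(A-ketal)cyclohexyl]propanoate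
Product: 19 benzyl (2R)-2-[(1R,3S,4R)-4-(3,3-dimethyl-6-oxocyclohex-1-en-1-yl)-3-(methoxycarbonyl)cyclohexyl]propanoate
Conditions: 1 M HCl, THF, rt
Reagents that add atoms: water, O
Why: Acid-catalysed ketal hydrolysis regenerates the ring A enone (C14 ketone, C13=C19), and both esters are stable to dilute aqueous acid at room temperature.

Step 14
Reactants: 19 benzyl (2R)-2-[(1R,3S,4R)-4-(3,3-dimethyl-6-oxocyclohex-1-en-1-yl)-3-(methoxycarbonyl)cyclohexyl]propanoate
Product: 21 benzyl (2R)-2-[(1R,3S,4R)-4-(3,3-dimethyl-6-oxocyclohexa-1,4-dien-1-yl)-3-(methoxycarbonyl)cyclohexyl]propanoate, via trimethylsilyl dienol ether 20 (not isolated)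
Conditions: LiHMDS, TMSCl, THF, −78 °C; then Pd(OAc)2, MeCN, rt
Reagents that add atoms: chlorotrimethylsilane, C[Si](C)(C)Cl (silicon of 20 only; no atom of it remains in 21)
Why: Saegusa–Ito oxidation: C15 is the only enolizable ketone position and is more acidic than the ester α-hydrogens, so the silyl dienol ether forms there and palladium diacetate introduces the C15=C16 alkene to give the cross-conjugated dienone.

Step 15
Reactants: 21 benzyl (2R)-2-[(1R,3S,4R)-4-(3,3-dimethyl-6-oxocyclohexa-1,4-dien-1-yl)-3-(methoxycarbonyl)cyclohexyl]propanoate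
Product: 23 benzyl (2R)-2-[(1R,3S,4R)-4-[(4R)-4-hydroxy-3,3-dimethyl-6-oxocyclohex-1-en-1-yl]-3-(methoxycarbonyl)cyclohexyl]propanoate, via C16 pinacol boronate 22 (not isolated)
Conditions: CuCl (5 mol%), NaOtBu (10 mol%), (R)-1-[(SP)-2-(diphenylphosphino)ferrocenyl]ethyldicyclohexylphosphine (6 mol%), B2pin2, MeOH, THF, rt; then NaBO3·4H2O, THF/H2O, 0 °C → rt
Reagents that add atoms: sodium perborate, [Na+].[O-]OB=O (oxygen of the C16 hydroxyl); bis(pinacolato)diboron, CC1(C)OB(OC1(C)C)B1OC(C)(C)C(C)(C)O1 (boron of 22 only)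
Why: Copper-catalysed asymmetric conjugate borylation followed by perborate oxidation with retention: the boryl copper adds to the α-unsubstituted enone alkene at C16 in preference to the α-substituted C13=C19 alkene, and the chiral bisphosphine, not the remote ring C stereocentres, sets 16R.

Step 16
Reactants: 23 benzyl (2R)-2-[(1R,3S,4R)-4-[(4R)-4-hydroxy-3,3-dimethyl-6-oxocyclohex-1-en-1-yl]-3-(methoxycarbonyl)cyclohexyl]propanoate
Product: 24 benzyl (2R)-2-[(1R,3S,4R)-4-[(4R)-4-(2-tert-butoxy-2-oxoethoxy)-3,3-dimethyl-6-oxocyclohex-1-en-1-yl]-3-(methoxycarbonyl)cyclohexyl]propanoate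
Conditions: N2CHCO2tBu (slow addition), Rh2(OAc)4 (2 mol%), CH2Cl2, rt
Reagents that add atoms: tert-butyl diazoacetate, CC(C)(C)OC(=O)C=[N+]=[N-]
Why: Rhodium carbenoid O–H insertion etherifies the hindered C16 alcohol under neutral conditions and so avoids the E1cB dehydration to the dienone that a base-mediated Williamson alkylation of this β-hydroxy ketone would cause.

Step 17
Reactants: 24 benzyl (2R)-2-[(1R,3S,4R)-4-[(4R)-4-(2-tert-butoxy-2-oxoethoxy)-3,3-dimethyl-6-oxocyclohex-1-en-1-yl]-3-(methoxycarbonyl)cyclohexyl]propanoate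
Product: 25 benzyl (2R)-2-[(1R,3S,4R)-4-[(4R)-4-(carboxymethoxy)-3,3-dimethyl-6-oxocyclohex-1-en-1-yl]-3-(methoxycarbonyl)cyclohexyl]propanoate
Conditions: TFA, CH2Cl2, 0 °C
Reagents that add atoms: none
Why: Acidolysis of the tert-butyl ester frees the α-alkoxy acetic acid, while the benzyl ester, the methyl ester and the β-alkoxy enone are stable to cold trifluoroacetic acid.

Step 18
Reactants: 25 benzyl (2R)-2-[(1R,3S,4R)-4-[(4R)-4-(carboxymethoxy)-3,3-dimethyl-6-oxocyclohex-1-en-1-yl]-3-(methoxycarbonyl)cyclohexyl]propanoate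
Product: 26 benzyl 2-[3-(methoxycarbonyl)-4-(8,8-dimethyl-3-oxo-6-oxabicyclo[3.2.1]octan-2-yl)cyclohexyl]propanoate (C2 and ring C as in 25; 16R; O17–C18 bridge from C16 to C19; C13–H)
Conditions: Ir[dF(CF3)ppy]2(dtbbpy)PF6 (1 mol%), K2HPO4 (1.2 equiv), DMF (0.02 M, degassed), blue LEDs (450 nm), rt
Reagents that add atoms: none
Why: The excited trivalent iridium photocatalyst oxidizes the carboxylate of 25 and loss of CO2 leaves the nucleophilic α-alkoxymethyl radical at C18, which adds to the electrophilic β-carbon C19 of the C13=C19 enone; the α-keto radical at C13 is then reduced by divalent iridium to the enolate and protonated. The closest known reaction type is the photoredox decarboxylative Giese addition of α-alkoxy carboxylic acids to enones, run here intramolecularly, and the bridging geometry is that of the iodolactonization in step 6, where an atom two bonds from a ring carbon also closes onto the ring position 1,3 to it. The tetrahydrofuran ring (C16, O17, C18, C19, C20) closes in the 5-exo-trig mode and, with ring A, gives the 6-oxabicyclo[3.2.1]octanone. The new stereocentre C19 is controlled by C16, because the one-carbon tether on the axial C16 oxygen reaches only its own face of the enone; C13 is left as an epimerizable CH (drawn with ring C equatorial) and is reset in step 19. The step needs attack at C19 rather than quenching of the radical or attack at C13, which the polarity match of a nucleophilic radical with the enone β-carbon and the high dilution secure, and it needs the β-alkoxy ketone to survive, which the weak base K2HPO4 at room temperature secures.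

Step 19
Reactants: 26 benzyl 2-[3-(methoxycarbonyl)-4-(8,8-dimethyl-3-oxo-6-oxabicyclo[3.2.1]octan-2-yl)cyclohexyl]propanoate
Product: 28 benzyl ester of the target, via C13 hydroxymethyl ketone 27 (not isolated)
Conditions: HCHO (37% aq., 5 equiv), K2CO3 (0.5 equiv), THF/H2O, 0 °C → rt
Reagents that add atoms: formaldehyde, C=O
Why: Base-mediated aldol addition to formaldehyde is reversible at both C13 and C15, but only the C13 adduct can lactonize onto the C10 methyl ester (six-membered ring), which drains the equilibrium, and formaldehyde should attack C13 anti to the C20 methyl that lies over the three-atom bridge, so C12 becomes equatorial and ring C axial as in the target.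

Step 20
Reactants: 28 benzyl ester of the target
Product: 29 CNP0152427.2
Conditions: H2 (1 atm), 10% Pd/C, EtOAc, rt
Reagents that add atoms: none
Why: Hydrogenolysis of the benzyl ester frees the C3 acid under neutral conditions that leave the lactone, the ketone and the ether bridge untouched.

**Compound list**

1 | 4,4-dimethylcyclohex-2-en-1-one | CC1(C)CCC(=O)C=C1 | starting material
2 | rac-trans-2,3-dibromo-4,4-dimethylcyclohexan-1-one | CC1(C)CCC(=O)[C@H](Br)[C@H]1Br | intermediate
3 | 2-bromo-4,4-dimethylcyclohex-2-en-1-one | CC1(C)CCC(=O)C(Br)=C1 | intermediate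
4 | 6-bromo-8,8-dimethyl-1,4-dioxaspiro[4.5]dec-6-ene | CC1(C)CCC2(OCCO2)C(Br)=C1 | intermediate
5 | 2-[(1E)-buta-1,3-dien-1-yl]-4,4,5,5-tetramethyl-1,3,2-dioxaborolane | C=C/C=C/B1OC(C)(C)C(C)(C)O1 | starting material
6 | 6-[(1E)-buta-1,3-dien-1-yl]-8,8-dimethyl-1,4-dioxaspiro[4.5]dec-6-ene | CC1(C)CCC2(OCCO2)C(/C=C/C=C)=C1 | intermediate
7 | 3-(prop-2-enoyl)-1,3-oxazolidin-2-one | C=CC(=O)N1CCOC1=O | starting material
8 | 3-{[(1S,2R)-2-(8,8-dimethyl-1,4-dioxaspiro[4.5]dec-6-en-6-yl)cyclohex-3-en-1-yl]carbonyl}-1,3-oxazolidin-2-one (ring A on C7 cis to the acyl group on C8) | C1C=C[C@@H](C2=CC(C)(C)CCC23OCCO3)[C@H](C1)C(=O)N4CCOC4=O | intermediate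
9 | (1S,2R)-2-(8,8-dimethyl-1,4-dioxaspiro[4.5]dec-6-en-6-yl)cyclohex-3-ene-1-carboxylic acid | C1C=C[C@@H](C2=CC(C)(C)CCC23OCCO3)[C@H](C1)C(=O)O | intermediate
10 | 4-iodo-8-(8,8-dimethyl-1,4-dioxaspiro[4.5]dec-6-en-6-yl)-6-oxabicyclo[3.2.1]octan-7-one (lactone C10–O–C6 cis-bridging; iodine on C5 trans to the lactone oxygen; ring A on bridge carbon C7) | C1[C@H](I)[C@@H]2[C@@H](C3=CC(C)(C)CCC34OCCO4)[C@H](C1)C(=O)O2 | intermediate
11 | 8-(8,8-dimethyl-1,4-dioxaspiro[4.5]dec-6-en-6-yl)-6-oxabicyclo[3.2.1]oct-3-en-7-one (C4=C5 alkene; allylic lactone oxygen on C6) | C1=C[C@@H]2[C@@H](C3=CC(C)(C)CCC34OCCO4)[C@H](C1)C(=O)O2 | intermediate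
12 | methyl all-cis-5-hydroxy-6-(8,8-dimethyl-1,4-dioxaspiro[4.5]dec-6-en-6-yl)cyclohex-3-ene-1-carboxylate (OH on C6, ring A on C7, CO2Me on C8 on one face) | C1=C[C@@H](O)[C@@H](C2=CC(C)(C)CCC23OCCO3)[C@H](C1)C(=O)OC | intermediate
13 | methyl 5-(propanoyloxy)-6-(8,8-dimethyl-1,4-dioxaspiro[4.5]dec-6-en-6-yl)cyclohex-3-ene-1-carboxylate (propanoate on C6 trans to ring A and to CO2Me) | C1=C[C@H](OC(=O)CC)[C@@H](C2=CC(C)(C)CCC23OCCO3)[C@H](C1)C(=O)OC | intermediate
14 | (Z)-O-trimethylsilyl ketene acetal of 13 (methyl cis to OSiMe3) | C1=C[C@H](O/C(=C/C)O[Si](C)(C)C)[C@@H](C2=CC(C)(C)CCC23OCCO3)[C@H](C1)C(=O)OC | intermediate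
15 | trimethylsilyl ester of 16 | C[C@@H](C(=O)O[Si](C)(C)C)[C@@H]1C=C[C@@H](C2=CC(C)(C)CCC23OCCO3)[C@H](C1)C(=O)OC | intermediate
16 | (2R)-2-[(1S,4R,5S)-5-(methoxycarbonyl)-4-(8,8-dimethyl-1,4-dioxaspiro[4.5]dec-6-en-6-yl)cyclohex-2-en-1-yl]propanoic acid (side chain on C4 trans to CO2Me and to ring A; C5=C6 alkene) | C[C@@H](C(=O)O)[C@@H]1C=C[C@@H](C2=CC(C)(C)CCC23OCCO3)[C@H](C1)C(=O)OC | intermediate
17 | benzyl (2R)-2-[(1S,4R,5S)-5-(methoxycarbonyl)-4-(8,8-dimethyl-1,4-dioxaspiro[4.5]dec-6-en-6-yl)cyclohex-2-en-1-yl]propanoate | C[C@@H](C(=O)OCc1ccccc1)[C@@H]1C=C[C@@H](C2=CC(C)(C)CCC23OCCO3)[C@H](C1)C(=O)OC | intermediate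
18 | benzyl (2R)-2-[(1R,3S,4R)-3-(methoxycarbonyl)-4-(8,8-dimethyl-1,4-dioxaspiro[4.5]dec-6-en-6-yl)cyclohexyl]propanoate | C[C@@H](C(=O)OCc1ccccc1)[C@@H]1CC[C@@H](C2=CC(C)(C)CCC23OCCO3)[C@H](C1)C(=O)OC | intermediate
19 | benzyl (2R)-2-[(1R,3S,4R)-4-(3,3-dimethyl-6-oxocyclohex-1-en-1-yl)-3-(methoxycarbonyl)cyclohexyl]propanoate | C[C@@H](C(=O)OCc1ccccc1)[C@@H]1CC[C@@H](C2=CC(C)(C)CCC2=O)[C@H](C1)C(=O)OC | intermediate
20 | trimethylsilyl dienol ether of 19 (3,3-dimethyl-6-(trimethylsilyloxy)cyclohexa-1,5-dien-1-yl on C7) | C[C@@H](C(=O)OCc1ccccc1)[C@@H]1CC[C@@H](C2=CC(C)(C)CC=C2O[Si](C)(C)C)[C@H](C1)C(=O)OC | intermediate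
21 | benzyl (2R)-2-[(1R,3S,4R)-4-(3,3-dimethyl-6-oxocyclohexa-1,4-dien-1-yl)-3-(methoxycarbonyl)cyclohexyl]propanoate | C[C@@H](C(=O)OCc1ccccc1)[C@@H]1CC[C@@H](C2=CC(C)(C)C=CC2=O)[C@H](C1)C(=O)OC | intermediate
22 | benzyl (2R)-2-[(1R,3S,4R)-4-[(4R)-3,3-dimethyl-6-oxo-4-(4,4,5,5-tetramethyl-1,3,2-dioxaborolan-2-yl)cyclohex-1-en-1-yl]-3-(methoxycarbonyl)cyclohexyl]propanoate | C[C@@H](C(=O)OCc1ccccc1)[C@@H]1CC[C@@H](C2=CC(C)(C)[C@H](B3OC(C)(C)C(C)(C)O3)CC2=O)[C@H](C1)C(=O)OC | intermediate
23 | benzyl (2R)-2-[(1R,3S,4R)-4-[(4R)-4-hydroxy-3,3-dimethyl-6-oxocyclohex-1-en-1-yl]-3-(methoxycarbonyl)cyclohexyl]propanoate | C[C@@H](C(=O)OCc1ccccc1)[C@@H]1CC[C@@H](C2=CC(C)(C)[C@H](O)CC2=O)[C@H](C1)C(=O)OC | intermediate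
24 | benzyl (2R)-2-[(1R,3S,4R)-4-[(4R)-4-(2-tert-butoxy-2-oxoethoxy)-3,3-dimethyl-6-oxocyclohex-1-en-1-yl]-3-(methoxycarbonyl)cyclohexyl]propanoate | C[C@@H](C(=O)OCc1ccccc1)[C@@H]1CC[C@@H](C2=CC(C)(C)[C@H](OCC(=O)OC(C)(C)C)CC2=O)[C@H](C1)C(=O)OC | intermediate
25 | benzyl (2R)-2-[(1R,3S,4R)-4-[(4R)-4-(carboxymethoxy)-3,3-dimethyl-6-oxocyclohex-1-en-1-yl]-3-(methoxycarbonyl)cyclohexyl]propanoate (C16 oxyacetic acid) | C[C@@H](C(=O)OCc1ccccc1)[C@@H]1CC[C@@H](C2=CC(C)(C)[C@H](OCC(=O)O)CC2=O)[C@H](C1)C(=O)OC | intermediate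
26 | benzyl 2-[3-(methoxycarbonyl)-4-(8,8-dimethyl-3-oxo-6-oxabicyclo[3.2.1]octan-2-yl)cyclohexyl]propanoate (C2 and ring C as in 25; 16R; ether bridge C16–O17–C18–C19; C13–H, ring C equatorial) | C[C@@H](C(=O)OCc1ccccc1)[C@@H]1CC[C@@H]([C@H]2C(=O)C[C@H]3OC[C@@H]2C3(C)C)[C@H](C1)C(=O)OC | intermediate
27 | C13 hydroxymethyl ketone of 26 (CH2OH on C13 anti to the C20 methyl over the three-atom bridge) | C[C@@H](C(=O)OCc1ccccc1)[C@@H]1CC[C@@H]([C@]2(CO)C(=O)C[C@H]3OC[C@@H]2C3(C)C)[C@H](C1)C(=O)OC | intermediate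
28 | benzyl ester of the target (δ-lactone C10–O11–C12–C13 closed) | C[C@@H](C(=O)OCc1ccccc1)[C@@H]1CC[C@@H]2[C@H](C1)C(=O)OC[C@]21C(=O)C[C@H]2OC[C@@H]1C2(C)C | intermediate
29 | CNP0152427.2 | C[C@@H](C(=O)O)[C@@H]1CC[C@@H]2[C@H](C1)C(=O)OC[C@]21C(=O)C[C@H]2OC[C@@H]1C2(C)C | target

Total step count: 20. Longest linear sequence: 20 steps, from 1 to 29; 5 and 7 are bought.

**Steps most likely to fail**

Step 18. Base-induced β-elimination of the C16 alkoxyacetate through the C15 enolate would return the dienone. Closure onto the neopentyl carbon C19 may also be slower than hydrogen-atom transfer to the C18 radical, which would leave a C16 methyl ether. The fallback sets out from 25. The acid is condensed with N-hydroxyphthalimide (N,N′-diisopropylcarbodiimide, cat. DMAP, CH2Cl2) to the N-(acyloxy)phthalimide F1. The same C18 radical is then generated reductively without base (Ru(bpy)3(PF6)2, diethyl 2,6-dimethyl-1,4-dihydropyridine-3,5-dicarboxylate, CH2Cl2, blue light). The dihydropyridine also supplies the hydrogen atom for C13, and the route is rejoined at 26.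

Step 19. Hydroxymethylation at C15 may be followed by dehydration to an exocyclic enone or by a second addition. Formaldehyde may attack the wrong face of C13. The ether bridge may open reversibly by β-elimination from the C15 enolate. The fallback sets out from 26. The more substituted C13=C14 trimethylsilyl enol ether F2 is made under equilibrating conditions (TMSCl, NaI, Et3N, MeCN). It is hydroxymethylated by a Lewis acid catalysed aqueous Mukaiyama aldol reaction with formaldehyde (Sc(OTf)3, THF/H2O), which gives 27 without a free enolate. Lactonization with catalytic camphorsulfonic acid in toluene rejoins the route at 28.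

Step 15. Facial discrimination by the catalyst may be weak at the neopentyl carbon C16. The second enone alkene may also be borylated. The β-hydroxy ketone may dehydrate back to the dienone during the oxidative work-up. The fallback sets out from 21. Nucleophilic asymmetric epoxidation of the α-unsubstituted C15=C16 alkene (H2O2, a 9-amino-9-deoxy-epi-cinchona alkaloid salt as iminium catalyst, dioxane) gives the 15,16-epoxy ketone F3. Its Cα–O bond is then cleaved reductively with sodium phenylselenide (from (PhSe)2 and NaBH4, AcOH, EtOH), and the route is rejoined at 23.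

**Further compounds**

F1 | step 18 | N-(acyloxy)phthalimide of 25 | C[C@@H](C(=O)OCc1ccccc1)[C@@H]1CC[C@@H](C2=CC(C)(C)[C@H](OCC(=O)ON3C(=O)c4ccccc4C3=O)CC2=O)[C@H](C1)C(=O)OC
F2 | step 19 | C13=C14 trimethylsilyl enol ether of 26 | C[C@@H](C(=O)OCc1ccccc1)[C@@H]1CC[C@@H](C2=C(O[Si](C)(C)C)C[C@H]3OC[C@@H]2C3(C)C)[C@H](C1)C(=O)OC
F3 | step 15 | 15,16-epoxy ketone of 21 (epoxide oxygen on the face of the later C16 hydroxyl) | C[C@@H](C(=O)OCc1ccccc1)[C@@H]1CC[C@@H](C2=CC(C)(C)[C@@H]3O[C@@H]3C2=O)[C@H](C1)C(=O)OC
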